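## Analysis of the target

The target is a ten-membered lactone (ring atoms O, C1–C9) with a 2-methyl group, a 3-acetoxy group, a Z olefin at C4=C5, a free hydroxyl at C8 and, on the ring carbinol C9, a 4-acetoxypentyl chain (C10–C14, acetate on C13). There are five stereocentres: C2 (R), C3 (R), C8 (S), C9 (R) and C13 (S). C2 and C3 are anti in the zigzag drawing, so methyl and acetoxy lie on the same ring face; C8 and C9 form an anti (erythro) 1,2-diol; C13 is too far from the ring to be controlled by it. The sensitive parts are the β-acetoxy lactone with its acidic C2–H (loss of acetate would give a 2,4-dienolide), the Z-allylic ester at C3, and the free C8 hydroxyl beside the lactone oxygen and two acetates (acyl migration). The synthesis is hard because a ten-membered ring closes against transannular strain, three secondary hydroxyls must end as two acetates and one free alcohol, and the anti C2/C3 pair must be set next to a Z olefin that may not isomerise. The strategy rests on the C3–C4 bond, which joins the carbinol carbon C3 to the olefin carbon C4 inside the ring. With C3 as a ketone this is an acyl–alkenyl bond, and C2, lying between the C1 and C3 carbonyls, epimerises freely, so the ring can be closed without any stereochemical load at C2/C3 and both centres can be set afterwards in one reduction.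

## Retrosynthetic reasoning

Protecting groups (22 from 21, 20 and 19). The C8 hydroxyl stays a tert-butyldimethylsilyl ether until the last step, so 22 comes from 21 by desilylation. Both acetates are introduced together on diol 20. This requires the C13 oxygen to carry a group that leaves before the C8 silyl ether, here a triethylsilyl ether (20 from 19). A C13 acetate could not have survived the organomagnesium step that builds the chain, and this choice gives one acetylation instead of two.

C3–H and C2 (19 from 18). The C3 carbinol is traced back to the ketone 18. In 18, C2 is flanked by two carbonyl groups and equilibrates, so one catalyst-controlled 1,2-reduction can set C3 and, through dynamic kinetic resolution, C2. The forward step has to reduce the carbonyl and not the olefin, and has to take the C2 epimer that leads to the 2,3-cis ring arrangement.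

C3–C4, the ring-closing bond (18 from 17). Cutting between the ketone carbon and the olefin carbon gives an acyl donor and an alkenyl iodide on one chain, tethered through the C9 ester. Both ends are stable and both are installed late. An aldehyde at C3 would be an enolised formyl ester and was excluded; a thioester is not. The forward reaction must form an sp2–sp2 bond at a thioester in the presence of an ordinary ester, keep the Z geometry and close a ten-membered ring.

C1–O9 and the acyl donor (17 from 16, from 14 and 15). The C1–C3 unit with its methyl branch is a methylmalonyl group. It is attached to the C9 hydroxyl of 14 by ring-opening of the cyclic malonate 15, which frees exactly one carboxyl group (16) for conversion into the 2-pyridyl thioester 17. No stereocentre has to be controlled here.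

Z-iodoalkene (14 from 13 and 12). The Z C4=C5–I unit is taken back to an iodoalkyne (13) and then to the silylalkyne 12. The silyl group protects the alkyne through the organometallic step and is exchanged for iodine directly; syn delivery of two hydrogen atoms then fixes the Z geometry.

C10–C11 (12 from 6 and 10 through 11). The chain is cut at the bond two carbons from C9, so that C9 arrives as the internal carbon of a terminal epoxide (6) and C13 arrives in a four-carbon nucleophile (11, made from 10). Attack at C10 leaves the C9–O bond untouched and frees only the C9 hydroxyl, while the C8 oxygen is already silylated. This gives the differentiation of the two diol oxygens without extra steps.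

C8 and C9 (6 from 5 and 4; 4 from 1 and 2 through 3). The anti relation is that of an erythro epoxy alcohol, which a Sharpless kinetic resolution of the racemic allylic alcohol 4 delivers directly (5). Compound 4 is one carbon–carbon bond away from the bromide 1 and acrolein 2.

Side-chain piece (10 from 9, 8 and 7). C13 is bought as the diol 7. Its primary hydroxyl becomes the leaving group and then the bromide; its secondary hydroxyl becomes the triethylsilyl ether.

## Alternatives that were turned down

Alternative 1: The lactone C9–O bond is cut and C9 is a plain allylic methylene in the seco acid A1. In the forward step, Pd(OAc)2 with 1,2-bis(phenylsulfinyl)ethane and benzoquinone would cleave an allylic C–H bond of the terminal allyl group, and the carboxylate would attack the π-allyl complex at C9 to give the 9-vinyl lactone A2. In its favour, ring and C9 stereocentre form together from an unactivated C–H bond, and C2/C3 would come from acyclic aldol chemistry, which is more predictable than a reduction inside a medium ring. Against it, A1 contains a second allylic system, the Z-allylic acetate at C3, which zerovalent palladium can ionise, and further allylic C–H bonds at C6. The C8/C9 relation would rest on substrate control in an unfamiliar ring size. The step also leaves only a vinyl group at C9, so the C11–C14 chain with its C13 centre must be added afterwards by olefin metathesis and a hydrogenation that has to spare the ring olefin. The chosen route has the whole side chain in place before ring closure and forms its ring bond at a site defined by an iodide and a thioester, at the price of two prefunctionalised ends.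

Alternative 2: The C5–C6 bond is cut. The precursor A3 is a C9 ester whose acyl part ends in a Z-alkenyl iodide at C5 and whose alcohol part carries a vinyl group at C8. Hydroboration of the vinyl group with 9-BBN and palladium-catalysed coupling of the C6 alkylborane with the iodide would give the bis-silyl lactone A4. In its favour, this ring closure belongs to a well-tested reaction class, and C2 and C3 are fixed before cyclisation, so there is no late stereochemical gamble; on these two points it is stronger than the chosen plan. Against it, the coupling needs aqueous base in the presence of a β-silyloxy ester with an acidic C2–H (elimination to a dienoate) and of the C13 acetate. The alkylpalladium intermediate can undergo β-hydride elimination in a slow medium-ring closure. The acid half of A3 needs its own stereoselective synthesis from an unstable Z-iodoenal and then an esterification of the hindered C9 hydroxyl. The chosen route builds C1–C3 from one commercial four-carbon reagent in two steps, runs its ring closure without base, and pays for this with an unprecedented cyclisation and a late reduction.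

Alternative 3: The C2–C3 bond is cut. The precursor A5 is the C9 2-bromopropanoate of a Z-enal; SmI2 would form a samarium enolate that adds to the aldehyde and gives the 3-hydroxy lactone A6. In its favour, samarium Reformatsky ring closures of medium lactones are established, the acyl piece is trivial, and the step is fast at low temperature; in precedent it is clearly stronger than the chosen key step. Against it, two stereocentres form in a ten-membered transition state with no reliable control, so up to four isomers are possible. The Z-enal is configurationally fragile, and SmI2 can reduce or couple the enal. If selectivity fails, the remedy is oxidation to the 3-ketone and a second reduction, which is the intermediate of the chosen route reached by a longer path. The chosen plan makes that ketone directly from a robust Z-iodoalkene and saves the oxidation; the Reformatsky closure is kept as the fallback.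

Key step: step 12

Remark on the chemistry: positions are numbered C1–C14 along the seco acid (C1 lactone carbonyl, C9 ring carbinol, C13 side-chain carbinol). Compounds 16, 17 and 18 are carried as mixtures of both C2 configurations on purpose; C2 is fixed in step 13.

## Route

Step 1
Reactants: 1 (4-bromobut-1-yn-1-yl)trimethylsilane; 2 acrolein
Product: 4 rac-7-(trimethylsilyl)hept-1-en-6-yn-3-ol, via Grignard reagent 3 (not isolated)
Conditions: Mg, THF, 25–40 °C; then 2, THF, −78 °C; aq. NH4Cl
Reagents that add atoms: none
Why: Grignard 1,2-addition to an enal at low temperature gives the secondary allylic alcohol; the silyl group keeps the alkyne free of an acidic proton. The product is racemic and is resolved in step 2.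

Step 2
Reactants: 4 rac-7-(trimethylsilyl)hept-1-en-6-yn-3-ol
Product: 5 (1S)-1-[(2R)-oxiran-2-yl]-5-(trimethylsilyl)pent-4-yn-1-ol
Conditions: Ti(OiPr)4 (20 mol%), L-(+)-diisopropyl tartrate (24 mol%), tBuOOH (0.45 equiv), 4 Å molecular sieves, CH2Cl2, −20 °C
Reagents that add atoms: tert-butyl hydroperoxide, CC(C)(C)OO
Why: Sharpless kinetic resolution: with L-(+)-tartrate the (S)-alcohol is epoxidised much faster than the (R)-alcohol, and on the olefin face that gives the erythro epoxy alcohol, so C8 (S) and C9 (R) are set together. The run is to be stopped near 45% conversion and unreacted (R)-4 is separated.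

Step 3
Reactants: 5 (1S)-1-[(2R)-oxiran-2-yl]-5-(trimethylsilyl)pent-4-yn-1-ol
Product: 6 tert-butyl(dimethyl){[(1S)-1-[(2R)-oxiran-2-yl]-5-(trimethylsilyl)pent-4-yn-1-yl]oxy}silane
Conditions: TBSCl, imidazole, DMF, 0 °C → rt
Reagents that add atoms: tert-butyldimethylsilyl chloride, CC(C)(C)[Si](C)(C)Cl
Why: Silylation under weakly basic conditions leaves the epoxide and the silylalkyne intact and avoids Payne rearrangement. The C8 oxygen is now marked as the one that stays protected to the end.

Step 4
Reactants: 7 (S)-butane-1,3-diol
Product: 8 (3S)-3-hydroxybutyl 4-methylbenzenesulfonate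
Conditions: TsCl, Et3N, Bu2SnO (2 mol%), CH2Cl2, 0 °C
Reagents that add atoms: 4-toluenesulfonyl chloride, Cc1ccc(cc1)S(=O)(=O)Cl
Why: Sulfonylation is selective for the primary hydroxyl of a primary/secondary diol. The C13 centre is taken unchanged from the chiral pool.

Step 5
Reactants: 8 (3S)-3-hydroxybutyl 4-methylbenzenesulfonate
Product: 9 (3S)-3-(triethylsilyloxy)butyl 4-methylbenzenesulfonate
Conditions: TESCl, imidazole, CH2Cl2, 0 °C
Reagents that add atoms: chlorotriethylsilane, CC[Si](Cl)(CC)CC
Why: Standard silylation of the secondary alcohol. Triethylsilyl is chosen because it can later be removed in the presence of the C8 tert-butyldimethylsilyl ether.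

Step 6
Reactants: 9 (3S)-3-(triethylsilyloxy)butyl 4-methylbenzenesulfonate
Product: 10 [(2S)-4-bromobutan-2-yl]oxy(triethyl)silane
Conditions: LiBr, acetone, 50 °C
Reagents that add atoms: lithium bromide, [Li+].[Br-]
Why: SN2 displacement of a primary tosylate by bromide (Finkelstein type) under neutral conditions that do not touch the silyl ether or C13.

Step 7
Reactants: 10 [(2S)-4-bromobutan-2-yl]oxy(triethyl)silane; 6 tert-butyl(dimethyl){[(1S)-1-[(2R)-oxiran-2-yl]-5-(trimethylsilyl)pent-4-yn-1-yl]oxy}silane
Product: 12 (5S,6R,10S)-5-(tert-butyldimethylsilyloxy)-10-(triethylsilyloxy)-1-(trimethylsilyl)undec-1-yn-6-ol, via Grignard reagent 11 (not isolated)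
Conditions: Mg, THF, rt → 40 °C; then 6, CuI (10 mol%), THF, −40 → −10 °C; aq. NH4Cl
Reagents that add atoms: none
Why: Copper-catalysed SN2 opening of the terminal epoxide at the unhindered C10 by the alkyl Grignard reagent; the C9–O bond is not broken, so C9 keeps its configuration and appears as the only free hydroxyl. Any minor C8/C9 enantiomer from step 2 becomes a diastereomer here and can be removed by chromatography.

Step 8
Reactants: 12 (5S,6R,10S)-5-(tert-butyldimethylsilyloxy)-10-(triethylsilyloxy)-1-(trimethylsilyl)undec-1-yn-6-ol
Product: 13 (5S,6R,10S)-5-(tert-butyldimethylsilyloxy)-1-iodo-10-(triethylsilyloxy)undec-1-yn-6-ol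
Conditions: NIS, AgNO3 (10 mol%), acetone, rt, dark
Reagents that add atoms: N-iodosuccinimide, O=C1CCC(=O)N1I
Why: Silver-catalysed iododesilylation converts a trimethylsilylalkyne directly into the 1-iodoalkyne through a silver acetylide. The free hydroxyl and both silyl ethers tolerate these near-neutral conditions.

Step 9
Reactants: 13 (5S,6R,10S)-5-(tert-butyldimethylsilyloxy)-1-iodo-10-(triethylsilyloxy)undec-1-yn-6-ol
Product: 14 (1Z,5S,6R,10S)-5-(tert-butyldimethylsilyloxy)-1-iodo-10-(triethylsilyloxy)undec-1-en-6-ol
Conditions: 2-nitrobenzenesulfonohydrazide, Et3N, THF/iPrOH (1:1), rt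
Reagents that add atoms: none
Why: Diimide, released from the sulfonyl hydrazide, transfers two hydrogen atoms to the iodoalkyne in a concerted syn fashion, which gives the Z-alkenyl iodide without touching the C–I bond.

Step 10
Reactants: 14 (1Z,5S,6R,10S)-5-(tert-butyldimethylsilyloxy)-1-iodo-10-(triethylsilyloxy)undec-1-en-6-ol; 15 2,2,5-trimethyl-1,3-dioxane-4,6-dione
Product: 16 3-{[(1Z,5S,6R,10S)-5-(tert-butyldimethylsilyloxy)-1-iodo-10-(triethylsilyloxy)undec-1-en-6-yl]oxy}-2-methyl-3-oxopropanoic acid (both C2 epimers)
Conditions: 15 (2.5 equiv), toluene, 90 °C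
Reagents that add atoms: none
Why: Thermal alcoholysis of a Meldrum's acid opens the dioxanedione, loses acetone and gives the malonic half ester, so the C9 hydroxyl is acylated and exactly one carboxyl group is left free. No base or coupling agent is needed.

Step 11
Reactants: 16 3-{[(1Z,5S,6R,10S)-5-(tert-butyldimethylsilyloxy)-1-iodo-10-(triethylsilyloxy)undec-1-en-6-yl]oxy}-2-methyl-3-oxopropanoic acid (both C2 epimers)
Product: 17 (1Z,5S,6R,10S)-5-(tert-butyldimethylsilyloxy)-1-iodo-10-(triethylsilyloxy)undec-1-en-6-yl 2-methyl-3-oxo-3-(pyridin-2-ylsulfanyl)propanoate (both C2 epimers)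
Conditions: 2,2'-dipyridyl disulfide, PPh3, CH2Cl2, 0 °C → rt
Reagents that add atoms: 2,2'-dipyridyl disulfide, c1ccc(nc1)SSc1ccccn1
Why: Redox condensation of a carboxylic acid with the disulfide and the phosphine (Mukaiyama-type thioesterification) gives the 2-pyridyl thioester under neutral conditions. The ester, the silyl ethers and the alkenyl iodide are untouched.

Step 12
Reactants: 17 (1Z,5S,6R,10S)-5-(tert-butyldimethylsilyloxy)-1-iodo-10-(triethylsilyloxy)undec-1-en-6-yl 2-methyl-3-oxo-3-(pyridin-2-ylsulfanyl)propanoate (both C2 epimers)
Product: 18 (4Z,8S,9R,13S)-8-(tert-butyldimethylsilyloxy)-2-methyl-3-oxo-13-(triethylsilyloxy)tetradec-4-en-9-olide (both C2 epimers)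
Conditions: NiBr2(dtbbpy) (30 mol%; dtbbpy = 4,4'-di-tert-butyl-2,2'-bipyridine), Cp2ZrCl2 (2 equiv), Zn dust (6 equiv), 1,3-dimethylimidazolidin-2-one, rt; 17 added over 12 h to 2 mM
Reagents that add atoms: none
Why: Proposed new method: zerovalent nickel, generated from NiBr2(dtbbpy) and zinc, should add oxidatively to the C4–I bond of 17 with retention of the Z geometry, the 2-pyridyl thioester, activated through chelation of its ring nitrogen and carbonyl oxygen by Cp2ZrCl2, then acylates the alkenylnickel species, and reductive elimination from the acyl(alkenyl)nickel intermediate forms C3–C4 while zinc returns nickel to the zerovalent state. The closest known reaction type is the nickel-catalysed, zinc-driven reductive ketone synthesis from alkenyl or alkyl iodides and 2-pyridyl thioesters run between two molecules; ring closure by an alkenylmetal at this ring size is known from the intramolecular Nozaki–Hiyama–Kishi reaction. The ten-membered ring closes by acyl substitution at C3 (formally 10-exo-trig, through an eleven-membered nickelacycle that contracts on reductive elimination); the cis C4=C5 bond holds both chain ends on one side and slow addition keeps free 17 near 2 mM so that cyclisation outruns dimerisation. No stereocentre is created: C2 enters and leaves as a mixture, and C8, C9 and C13 are not involved. The step needs reaction at the thioester only, which is secured because only the 2-pyridyl thioester can chelate and be activated, the C1 ester and the silyl ethers being inert to alkenylnickel species. It also needs the Z olefin to survive, which follows from stereoretentive oxidative addition and the configurational stability of alkenylnickel intermediates at room temperature.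

Step 13
Reactants: 18 (4Z,8S,9R,13S)-8-(tert-butyldimethylsilyloxy)-2-methyl-3-oxo-13-(triethylsilyloxy)tetradec-4-en-9-olide (both C2 epimers)
Product: 19 (2R,3R,4Z,8S,9R,13S)-8-(tert-butyldimethylsilyloxy)-3-hydroxy-2-methyl-13-(triethylsilyloxy)tetradec-4-en-9-olide
Conditions: RuCl[(S,S)-TsDPEN](p-cymene) (5 mol%), HCO2H/Et3N (5:2), CH2Cl2, rt
Reagents that add atoms: none
Why: Noyori–Ikariya asymmetric transfer hydrogenation with dynamic kinetic resolution: the C2 epimers of 18 interconvert through the enol in the amine buffer, the (S,S)-catalyst delivers hydride to the C3 face that places the alkenyl arm next to the arene ligand (3R), and within the ring hydride should enter anti to the C2 methyl group, so the faster-reacting epimer gives the 2,3-cis (2R,3R) alcohol. The outer-sphere Ru–H/N–H transfer is matched to carbonyl groups, and the twisted Z-enone is therefore expected to be reduced at C=O only.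

Step 14
Reactants: 19 (2R,3R,4Z,8S,9R,13S)-8-(tert-butyldimethylsilyloxy)-3-hydroxy-2-methyl-13-(triethylsilyloxy)tetradec-4-en-9-olide
Product: 20 (2R,3R,4Z,8S,9R,13S)-8-(tert-butyldimethylsilyloxy)-3,13-dihydroxy-2-methyltetradec-4-en-9-olide
Conditions: PPTS (20 mol%), MeOH/CH2Cl2 (1:1), 0 °C
Reagents that add atoms: none
Why: Mild acid-catalysed methanolysis removes the unhindered triethylsilyl ether much faster than the hindered secondary tert-butyldimethylsilyl ether at C8. Any triethylsilyl ether already lost under the formic acid of step 13 converges on the same diol.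

Step 15
Reactants: 20 (2R,3R,4Z,8S,9R,13S)-8-(tert-butyldimethylsilyloxy)-3,13-dihydroxy-2-methyltetradec-4-en-9-olide
Product: 21 (2R,3R,4Z,8S,9R,13S)-3,13-diacetoxy-8-(tert-butyldimethylsilyloxy)-2-methyltetradec-4-en-9-olide
Conditions: Ac2O, pyridine, DMAP (5 mol%), CH2Cl2, 0 °C
Reagents that add atoms: acetic anhydride, CC(=O)OC(C)=O
Why: Nucleophile-catalysed acetylation of both free secondary hydroxyls in one operation, with the C8 oxygen still silylated. Low temperature and a weak base keep the β-acetoxy lactone from eliminating.

Step 16
Reactants: 21 (2R,3R,4Z,8S,9R,13S)-3,13-diacetoxy-8-(tert-butyldimethylsilyloxy)-2-methyltetradec-4-en-9-olide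
Product: 22 (2R,3R,4Z,8S,9R,13S)-3,13-diacetoxy-8-hydroxy-2-methyltetradec-4-en-9-olide (CNP0192248.1)
Conditions: HF·pyridine, pyridine, THF, 0 °C → rt
Reagents that add atoms: none
Why: Buffered hydrogen fluoride cleaves the silyl ether without the basicity of fluoride salts, so acetyl migration to the new C8 hydroxyl, translactonisation and elimination at C3 are not expected.

## Compound list

1 | (4-bromobut-1-yn-1-yl)trimethylsilane | C[Si](C)(C)C#CCCBr | starting material
2 | acrolein | C=CC=O | starting material
3 | [4-(trimethylsilyl)but-3-yn-1-yl]magnesium bromide | C[Si](C)(C)C#CCC[Mg]Br | intermediate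
4 | rac-7-(trimethylsilyl)hept-1-en-6-yn-3-ol | C=CC(O)CCC#C[Si](C)(C)C | intermediate
5 | (1S)-1-[(2R)-oxiran-2-yl]-5-(trimethylsilyl)pent-4-yn-1-ol | C[Si](C)(C)C#CCC[C@H](O)[C@H]1CO1 | intermediate
6 | tert-butyl(dimethyl){[(1S)-1-[(2R)-oxiran-2-yl]-5-(trimethylsilyl)pent-4-yn-1-yl]oxy}silane | C[Si](C)(C)C#CCC[C@H](O[Si](C)(C)C(C)(C)C)[C@H]1CO1 | intermediate
7 | (S)-butane-1,3-diol | C[C@H](O)CCO | starting material
8 | (3S)-3-hydroxybutyl 4-methylbenzenesulfonate | C[C@H](O)CCOS(=O)(=O)c1ccc(C)cc1 | intermediate
9 | (3S)-3-(triethylsilyloxy)butyl 4-methylbenzenesulfonate | CC[Si](CC)(CC)O[C@@H](C)CCOS(=O)(=O)c1ccc(C)cc1 | intermediate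
10 | [(2S)-4-bromobutan-2-yl]oxy(triethyl)silane | CC[Si](CC)(CC)O[C@@H](C)CCBr | intermediate
11 | [(3S)-3-(triethylsilyloxy)butyl]magnesium bromide | CC[Si](CC)(CC)O[C@@H](C)CC[Mg]Br | intermediate
12 | (5S,6R,10S)-5-(tert-butyldimethylsilyloxy)-10-(triethylsilyloxy)-1-(trimethylsilyl)undec-1-yn-6-ol | CC[Si](CC)(CC)O[C@@H](C)CCC[C@@H](O)[C@@H](O[Si](C)(C)C(C)(C)C)CCC#C[Si](C)(C)C | intermediate
13 | (5S,6R,10S)-5-(tert-butyldimethylsilyloxy)-1-iodo-10-(triethylsilyloxy)undec-1-yn-6-ol | CC[Si](CC)(CC)O[C@@H](C)CCC[C@@H](O)[C@@H](O[Si](C)(C)C(C)(C)C)CCC#CI | intermediate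
14 | (1Z,5S,6R,10S)-5-(tert-butyldimethylsilyloxy)-1-iodo-10-(triethylsilyloxy)undec-1-en-6-ol | CC[Si](CC)(CC)O[C@@H](C)CCC[C@@H](O)[C@@H](O[Si](C)(C)C(C)(C)C)CC/C=C\I | intermediate
15 | 2,2,5-trimethyl-1,3-dioxane-4,6-dione | CC1C(=O)OC(C)(C)OC1=O | starting material
16 | 3-{[(1Z,5S,6R,10S)-5-(tert-butyldimethylsilyloxy)-1-iodo-10-(triethylsilyloxy)undec-1-en-6-yl]oxy}-2-methyl-3-oxopropanoic acid (both C2 epimers) | CC[Si](CC)(CC)O[C@@H](C)CCC[C@@H](OC(=O)C(C)C(=O)O)[C@@H](O[Si](C)(C)C(C)(C)C)CC/C=C\I | intermediate
17 | (1Z,5S,6R,10S)-5-(tert-butyldimethylsilyloxy)-1-iodo-10-(triethylsilyloxy)undec-1-en-6-yl 2-methyl-3-oxo-3-(pyridin-2-ylsulfanyl)propanoate (both C2 epimers) | CC[Si](CC)(CC)O[C@@H](C)CCC[C@@H](OC(=O)C(C)C(=O)Sc1ccccn1)[C@@H](O[Si](C)(C)C(C)(C)C)CC/C=C\I | intermediate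
18 | (4Z,8S,9R,13S)-8-(tert-butyldimethylsilyloxy)-2-methyl-3-oxo-13-(triethylsilyloxy)tetradec-4-en-9-olide (both C2 epimers) | CC[Si](CC)(CC)O[C@@H](C)CCC[C@H]1OC(=O)C(C)C(=O)/C=C\CC[C@@H]1O[Si](C)(C)C(C)(C)C | intermediate
19 | (2R,3R,4Z,8S,9R,13S)-8-(tert-butyldimethylsilyloxy)-3-hydroxy-2-methyl-13-(triethylsilyloxy)tetradec-4-en-9-olide | CC[Si](CC)(CC)O[C@@H](C)CCC[C@H]1OC(=O)[C@H](C)[C@H](O)/C=C\CC[C@@H]1O[Si](C)(C)C(C)(C)C | intermediate
20 | (2R,3R,4Z,8S,9R,13S)-8-(tert-butyldimethylsilyloxy)-3,13-dihydroxy-2-methyltetradec-4-en-9-olide | C[C@H](O)CCC[C@H]1OC(=O)[C@H](C)[C@H](O)/C=C\CC[C@@H]1O[Si](C)(C)C(C)(C)C | intermediate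
21 | (2R,3R,4Z,8S,9R,13S)-3,13-diacetoxy-8-(tert-butyldimethylsilyloxy)-2-methyltetradec-4-en-9-olide | CC(=O)O[C@@H](C)CCC[C@H]1OC(=O)[C@H](C)[C@H](OC(C)=O)/C=C\CC[C@@H]1O[Si](C)(C)C(C)(C)C | intermediate
22 | (2R,3R,4Z,8S,9R,13S)-3,13-diacetoxy-8-hydroxy-2-methyltetradec-4-en-9-olide (CNP0192248.1) | CC(=O)O[C@@H](C)CCC[C@H]1OC(=O)[C@H](C)[C@H](OC(C)=O)/C=C\CC[C@@H]1O | target

## Step count and least certain steps

Total: 16 steps. Longest linear sequence: 13 steps (from 1 and 2 through steps 1–3 and 7–16; the branch from 7 through steps 4–6 is equally long).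

Step 12 (key step, proposed new method). Three processes are most likely to go wrong. Coupling between two molecules may outrun the strained ten-membered closure and give dimers and oligomers. The alkenylmetal intermediate may be protonated by the acidic C2–H of the malonyl unit, which would give the des-iodo terminal olefin. The pyridine-2-thiolate that is released may add in conjugate fashion to the new enone and erode the Z geometry. The fallback closes the ring at C2–C3 by known chemistry; it sets out from 14 and returns at 18. Palladium-catalysed reductive carbonylation of the alkenyl iodide of 14 (Pd(PPh3)4, CO at 1 atm, Bu3SnH added slowly, THF, 50 °C) should give (2Z,6S,7R,11S)-6-(tert-butyldimethylsilyloxy)-7-hydroxy-11-(triethylsilyloxy)dodec-2-enal F1. Acylation of its free hydroxyl with 2-bromopropanoyl bromide and pyridine at −20 °C gives the 2-bromopropanoate of that enal F2. SmI2 in THF at −78 °C under high dilution then forms the samarium enolate, which adds to the aldehyde in an intramolecular Reformatsky reaction and gives (4Z,8S,9R,13S)-8-(tert-butyldimethylsilyloxy)-3-hydroxy-2-methyl-13-(triethylsilyloxy)tetradec-4-en-9-olide F3 as a mixture at C2 and C3. Dess–Martin periodinane oxidises F3 to 18, and step 13 sets C2 and C3 whatever the composition of that mixture.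

Step 13. The ring conformation, and not the catalyst, may decide which carbonyl face is open, giving poor facial selectivity at C3 or the 2,3-trans isomer; conjugate reduction of the enone is a second risk. The fallback gives up the dynamic resolution; it sets out from 18 and returns at 19. Corey–Bakshi–Shibata reduction with catecholborane and (R)-2-methyl-CBS-oxazaborolidine in toluene at −78 °C (the enantiomer expected to give 3R if the alkenyl arm acts as the larger group) reduces both C2 epimers without equilibration. It should give 19 together with (2S,3R,4Z,8S,9R,13S)-8-(tert-butyldimethylsilyloxy)-3-hydroxy-2-methyl-13-(triethylsilyloxy)tetradec-4-en-9-olide F4. The two are separated by chromatography, and F4 is returned to 18 by Dess–Martin oxidation and reduced again.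

Step 10. Acylation of the C9 hydroxyl, which is shielded by the neighbouring silyloxy group, may be slow; prolonged heating can then bring decarboxylation of the half ester or loss of the triethylsilyl group. The fallback puts the thioester into the acylating agent and needs no heating of the substrate; it sets out from 14 and 15 and returns at 17. Thiolysis of 15 with pyridine-2-thiol in toluene at 80 °C gives 2-methyl-3-oxo-3-(pyridin-2-ylsulfanyl)propanoic acid F5. F5 is coupled with 14 by 1-ethyl-3-(3-dimethylaminopropyl)carbodiimide hydrochloride in CH2Cl2 at 0 °C, through the acyl ketene, to give 17 directly; steps 10 and 11 are then both replaced.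

Step 2. Epoxidation of a monosubstituted olefin is slow, and an incomplete or over-run resolution would lower the enantiomeric purity of all later compounds and caps the yield at half. The fallback takes C9 from the chiral pool; it sets out from 3 and returns at 6. Addition of 3 to (R)-2,2-dimethyl-1,3-dioxolane-4-carbaldehyde in THF at −78 °C should favour the anti (Felkin–Anh) adduct (1S)-1-[(4R)-2,2-dimethyl-1,3-dioxolan-4-yl]-5-(trimethylsilyl)pent-4-yn-1-ol F6, with the syn isomer removed by chromatography. Silylation (TBSCl, imidazole) gives its tert-butyldimethylsilyl ether F7. Aqueous acetic acid at room temperature removes the acetonide to give (2R,3S)-3-(tert-butyldimethylsilyloxy)-7-(trimethylsilyl)hept-6-yne-1,2-diol F8. Selective tosylation of the primary hydroxyl (TsCl, Et3N, Bu2SnO cat.) gives (2R,3S)-3-(tert-butyldimethylsilyloxy)-2-hydroxy-7-(trimethylsilyl)hept-6-yn-1-yl 4-methylbenzenesulfonate F9, and NaH in THF at 0 °C closes the epoxide to 6.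

## Further compounds

F1 | step 12 | (2Z,6S,7R,11S)-6-(tert-butyldimethylsilyloxy)-7-hydroxy-11-(triethylsilyloxy)dodec-2-enal | CC[Si](CC)(CC)O[C@@H](C)CCC[C@@H](O)[C@@H](O[Si](C)(C)C(C)(C)C)CC/C=C\C=O
F2 | step 12 | (2Z,6S,7R,11S)-6-(tert-butyldimethylsilyloxy)-1-oxo-11-(triethylsilyloxy)dodec-2-en-7-yl 2-bromopropanoate | CC[Si](CC)(CC)O[C@@H](C)CCC[C@@H](OC(=O)C(C)Br)[C@@H](O[Si](C)(C)C(C)(C)C)CC/C=C\C=O
F3 | step 12 | (4Z,8S,9R,13S)-8-(tert-butyldimethylsilyloxy)-3-hydroxy-2-methyl-13-(triethylsilyloxy)tetradec-4-en-9-olide (mixture at C2 and C3) | CC[Si](CC)(CC)O[C@@H](C)CCC[C@H]1OC(=O)C(C)C(O)/C=C\CC[C@@H]1O[Si](C)(C)C(C)(C)C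
F4 | step 13 | (2S,3R,4Z,8S,9R,13S)-8-(tert-butyldimethylsilyloxy)-3-hydroxy-2-methyl-13-(triethylsilyloxy)tetradec-4-en-9-olide | CC[Si](CC)(CC)O[C@@H](C)CCC[C@H]1OC(=O)[C@@H](C)[C@H](O)/C=C\CC[C@@H]1O[Si](C)(C)C(C)(C)C
F5 | step 10 | 2-methyl-3-oxo-3-(pyridin-2-ylsulfanyl)propanoic acid | CC(C(=O)O)C(=O)Sc1ccccn1
F6 | step 2 | (1S)-1-[(4R)-2,2-dimethyl-1,3-dioxolan-4-yl]-5-(trimethylsilyl)pent-4-yn-1-ol | C[Si](C)(C)C#CCC[C@H](O)[C@H]1COC(C)(C)O1
F7 | step 2 | tert-butyl{[(1S)-1-[(4R)-2,2-dimethyl-1,3-dioxolan-4-yl]-5-(trimethylsilyl)pent-4-yn-1-yl]oxy}dimethylsilane | C[Si](C)(C)C#CCC[C@H](O[Si](C)(C)C(C)(C)C)[C@H]1COC(C)(C)O1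
F8 | step 2 | (2R,3S)-3-(tert-butyldimethylsilyloxy)-7-(trimethylsilyl)hept-6-yne-1,2-diol | C[Si](C)(C)C#CCC[C@H](O[Si](C)(C)C(C)(C)C)[C@H](O)CO
F9 | step 2 | (2R,3S)-3-(tert-butyldimethylsilyloxy)-2-hydroxy-7-(trimethylsilyl)hept-6-yn-1-yl 4-methylbenzenesulfonate | C[Si](C)(C)C#CCC[C@H](O[Si](C)(C)C(C)(C)C)[C@H](O)COS(=O)(=O)c1ccc(C)cc1
A1 | alternative 1 | (2R,3R,4Z,8S)-3-acetoxy-8-(tert-butyldimethylsilyloxy)-2-methylundeca-4,10-dienoic acid | OC(=O)[C@H](C)[C@H](OC(C)=O)/C=C\CC[C@@H](CC=C)O[Si](C)(C)C(C)(C)C
A2 | alternative 1 | (2R,3R,4Z,8S,9R)-3-acetoxy-8-(tert-butyldimethylsilyloxy)-2-methylundeca-4,10-dien-9-olide | C=C[C@H]1OC(=O)[C@H](C)[C@H](OC(C)=O)/C=C\CC[C@@H]1O[Si](C)(C)C(C)(C)C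
A3 | alternative 2 | C9 ester of the C6–C14 vinyl carbinol (8-O-tert-butyldimethylsilyl, 13-O-acetyl) with (4Z)-5-iodo-2-methyl-3-(triethylsilyloxy)pent-4-enoic acid, configuration as in the SMILES | CC(=O)O[C@@H](C)CCC[C@@H](OC(=O)[C@H](C)[C@H](O[Si](CC)(CC)CC)/C=C\I)[C@@H](O[Si](C)(C)C(C)(C)C)C=C
A4 | alternative 2 | (2R,3R,4Z,8S,9R,13S)-13-acetoxy-8-(tert-butyldimethylsilyloxy)-2-methyl-3-(triethylsilyloxy)tetradec-4-en-9-olide | CC(=O)O[C@@H](C)CCC[C@H]1OC(=O)[C@H](C)[C@H](O[Si](CC)(CC)CC)/C=C\CC[C@@H]1O[Si](C)(C)C(C)(C)C
A5 | alternative 3 | C9 2-bromopropanoate of the (2Z)-enal of the C3–C14 chain (8-O-tert-butyldimethylsilyl, 13-O-acetyl), configuration as in the SMILES | CC(=O)O[C@@H](C)CCC[C@@H](OC(=O)C(C)Br)[C@@H](O[Si](C)(C)C(C)(C)C)CC/C=C\C=O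
A6 | alternative 3 | (2R,3R,4Z,8S,9R,13S)-13-acetoxy-8-(tert-butyldimethylsilyloxy)-3-hydroxy-2-methyltetradec-4-en-9-olide | CC(=O)O[C@@H](C)CCC[C@H]1OC(=O)[C@H](C)[C@H](O)/C=C\CC[C@@H]1O[Si](C)(C)C(C)(C)C
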